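**Plan**

- Retrosynthesis: C1–C8a and C3=C4 of the dihydronaphthalene are cut together, a [3+3] split into a benzaldehyde and a pyranyl-alkylidene succinate with a phosphonate on the future C3. Further back: the pyranyl–CH=C alkene (future C1–C2, first Horner–Wadsworth–Emmons), the future C2–C3 bond (a phosphonoacetate carbanion alkylated by its α-bromo derivative) and the pyranone ring (oxalate plus 3-methylbut-2-enoate).
- Enabling feature: C8a is para to O6 (nucleophilic); C1 is the β-carbon of the C2 carboxyl and carries the electron-poor pyranone (electrophilic); C4 is an aldehyde-derived CH next to the C3 carboxyl. Ring B is thus a latent aryl triene C8a=C4a–C4=C3–C2=C1 that olefination assembles and acid closes.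
- Forward order: pyranone ring, its 4-carbaldehyde, the bis-phosphonate, the exocyclic alkene, then ring B (olefination and acid-induced closure in one flask), resolution, global demethylation.
- Stereochemistry: the 1,2-trans relation arises in the ring closure (enol protonation under thermodynamic control). The absolute configuration comes from resolution of the racemic triester on a chiral phase. C1–H and C2–H are both acidic, so only neutral or acidic conditions follow the ring closure.

Key step: step 6

Remark: racemates are written as both enantiomers joined by a dot; stereocentres that are destroyed later are left undefined; no enantioselective variant of the ring closure is assumed.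

**Step 1**
Reactants: 1 dimethyl oxalate; 2 methyl 3-methylbut-2-enoate
Product: 3 methyl 4-methyl-2-oxo-2H-pyran-6-carboxylate
Conditions: KOMe, Et2O/MeOH, 0 °C to rt; then HCl, MeOH, reflux
Reagents that add atoms: none
Why: Vinylogous Claisen condensation, in which the potassium dienolate of 2 is acylated at its γ-carbon by the oxalate and acid then closes the (Z)-2-hydroxydienoate onto the ester (enol lactonisation), the classical oxalate route to 6-carboxy-2-pyranones; no stereocentre is formed.

**Step 2**
Reactants: 3 methyl 4-methyl-2-oxo-2H-pyran-6-carboxylate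
Product: 4 methyl 4-formyl-2-oxo-2H-pyran-6-carboxylate
Conditions: SeO2, 1,4-dioxane, reflux
Reagents that add atoms: selenium dioxide, O=[Se]=O
Why: Riley oxidation of the 4-methyl group, which is vinylogously activated by the lactone carbonyl as in 4-methylcoumarins, should stop at the aldehyde while ring and ester stay untouched.

**Step 3**
Reactants: 5 methyl 2-(diethoxyphosphoryl)acetate
Product: 6 methyl 2-bromo-2-(diethoxyphosphoryl)acetate (racemic)
Conditions: NaH (1.0 equiv), THF, 0 °C; then added slowly to Br2 (1.05 equiv), CH2Cl2, −78 °C
Reagents that add atoms: bromine, BrBr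
Why: Electrophilic α-bromination of the sodium enolate of the phosphonoacetate; inverse addition keeps bromine in excess over the enolate, so the more acidic monobromide should not be deprotonated and brominated a second time.

**Step 4**
Reactants: 5 methyl 2-(diethoxyphosphoryl)acetate; 6 methyl 2-bromo-2-(diethoxyphosphoryl)acetate
Product: 7 dimethyl 2,3-bis(diethoxyphosphoryl)butanedioate (mixture of diastereomers)
Conditions: 5, NaH (1.0 equiv), THF, 0 °C; then 6 (1.0 equiv), −78 °C to rt
Reagents that add atoms: none
Why: C-alkylation (SN2) of the stabilised phosphonoacetate carbanion by the α-bromo ester, the bond formation by which halomalonates and sodiomalonates give ethanetetracarboxylates; halogen transfer between the two partners is degenerate and harmless, and the diastereomer mixture is of no consequence.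

**Step 5**
Reactants: 7 dimethyl 2,3-bis(diethoxyphosphoryl)butanedioate; 4 methyl 4-formyl-2-oxo-2H-pyran-6-carboxylate
Product: 8 dimethyl 2-(diethoxyphosphoryl)-3-{[6-(methoxycarbonyl)-2-oxo-2H-pyran-4-yl]methylidene}butanedioate (pyranyl trans to the ester on the alkene carbon, racemic at C2)
Conditions: 7 (1.2 equiv), NaH (1.1 equiv), THF, 0 °C; then 4, −78 °C to 0 °C; AcOH quench
Reagents that add atoms: none
Why: Horner–Wadsworth–Emmons olefination with one of the two phosphonate carbanions, the aldehyde being consumed as the β-alkoxyphosphonate at low temperature before the more acidic product can compete; the alkene geometry is not critical because both isomers converge in step 6.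

**Step 6**
Reactants: 8 dimethyl 2-(diethoxyphosphoryl)-3-{[6-(methoxycarbonyl)-2-oxo-2H-pyran-4-yl]methylidene}butanedioate; 9 3,4-dimethoxybenzaldehyde
Product: 11 dimethyl (1RS,2SR)-6,7-dimethoxy-1-[6-(methoxycarbonyl)-2-oxo-2H-pyran-4-yl]-1,2-dihydronaphthalene-2,3-dicarboxylate (racemic trans), via (2E,3E)-triene triester 10 (not isolated)
Conditions: DBU (1.2 equiv), CH2Cl2, 0 to 40 °C; then CF3SO3H (excess), 0 °C to rt, same flask
Reagents that add atoms: none
Why: The delocalised phosphonate anion of 8 olefinates 9 (Horner–Wadsworth–Emmons, making C3=C4 of the target) to give triene 10, and triflic acid then protonates the ester conjugated with the pyranyl alkylidene so that C8a of the dimethoxyphenyl ring adds to that alkylidene carbon (making C1–C8a), after which the arenium ion loses a proton and the ester enol tautomerises. The closest known reaction type is the triflic-acid cyclisation of (E,E)-2,3-bis(arylmethylidene)succinates to trans-1-aryl-1,2-dihydronaphthalene-2,3-dicarboxylates, a cationic 6π (Friedel–Crafts conjugate addition) closure, here run in the flask in which the triene is made. Ring B closes in the 6-endo-trig mode, the aryl carbon para to a methoxy group attacking the β-carbon of the unsaturated ester. C1 forms without a chiral influence, so 11 is racemic, and C2 is set relative to C1 by protonation of the enol and acid equilibration to the more stable 1,2-trans arrangement. The step needs the benzene ring and not the pyranone to act as the nucleophile, and attack at the CH terminus and not at the ester-bearing carbon: in triflic acid the pyranone is O-protonated and inert, and closure at the CH terminus gives a six-membered ring with a tertiary centre whereas the alternative needs a quaternary centre in a five-membered ring. Geometric isomers of 8 and 10 converge because protonation of the alkenes is reversible.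

**Step 7**
Reactants: 11 dimethyl (1RS,2SR)-6,7-dimethoxy-1-[6-(methoxycarbonyl)-2-oxo-2H-pyran-4-yl]-1,2-dihydronaphthalene-2,3-dicarboxylate
Product: 12 dimethyl (1R,2S)-6,7-dimethoxy-1-[6-(methoxycarbonyl)-2-oxo-2H-pyran-4-yl]-1,2-dihydronaphthalene-2,3-dicarboxylate
Conditions: preparative SFC, immobilised polysaccharide chiral phase, CO2/MeOH, no basic additive
Reagents that add atoms: none
Why: Resolution of the racemate by chromatography on a chiral stationary phase under neutral conditions, which leaves the two CH-acidic stereocentres untouched; the (1R,2S) enantiomer is to be assigned by ECD or X-ray analysis and taken on.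

**Step 8**
Reactants: 12 dimethyl (1R,2S)-6,7-dimethoxy-1-[6-(methoxycarbonyl)-2-oxo-2H-pyran-4-yl]-1,2-dihydronaphthalene-2,3-dicarboxylate
Product: 13 (1R,2S)-1-(6-carboxy-2-oxo-2H-pyran-4-yl)-6,7-dihydroxy-1,2-dihydronaphthalene-2,3-dicarboxylic acid
Conditions: BBr3 (excess), CH2Cl2, −78 °C to rt; then H2O, 0 °C
Reagents that add atoms: none
Why: Lewis-acid dealkylation, in which BBr3 should cleave the two aryl methyl ethers and, at room temperature, the three methyl esters by bromide attack on the O-methyl groups, while the pyranone ring oxygen is bound only to sp2 carbons and cannot be cleaved this way; no base is present, so C1 and C2 keep their configuration.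

**Compound list**

1 | dimethyl oxalate | COC(=O)C(=O)OC | starting material
2 | methyl 3-methylbut-2-enoate | COC(=O)C=C(C)C | starting material
3 | methyl 4-methyl-2-oxo-2H-pyran-6-carboxylate | COC(=O)c1cc(C)cc(=O)o1 | intermediate
4 | methyl 4-formyl-2-oxo-2H-pyran-6-carboxylate | COC(=O)c1cc(C=O)cc(=O)o1 | intermediate
5 | methyl 2-(diethoxyphosphoryl)acetate | CCOP(=O)(CC(=O)OC)OCC | starting material
6 | methyl 2-bromo-2-(diethoxyphosphoryl)acetate (racemic) | CCOP(=O)(OCC)C(Br)C(=O)OC | intermediate
7 | dimethyl 2,3-bis(diethoxyphosphoryl)butanedioate (diastereomer mixture) | CCOP(=O)(OCC)C(C(=O)OC)C(C(=O)OC)P(=O)(OCC)OCC | intermediate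
8 | dimethyl 2-(diethoxyphosphoryl)-3-{[6-(methoxycarbonyl)-2-oxo-2H-pyran-4-yl]methylidene}butanedioate (pyranyl trans to the ester on the alkene carbon, racemic at C2) | CCOP(=O)(OCC)C(C(=O)OC)/C(C(=O)OC)=C\c1cc(C(=O)OC)oc(=O)c1 | intermediate
9 | 3,4-dimethoxybenzaldehyde | COc1ccc(C=O)cc1OC | starting material
10 | dimethyl (2E,3E)-2-[(3,4-dimethoxyphenyl)methylidene]-3-{[6-(methoxycarbonyl)-2-oxo-2H-pyran-4-yl]methylidene}butanedioate | COC(=O)C(=C/c1ccc(OC)c(OC)c1)/C(C(=O)OC)=C\c1cc(C(=O)OC)oc(=O)c1 | intermediate
11 | dimethyl (1RS,2SR)-6,7-dimethoxy-1-[6-(methoxycarbonyl)-2-oxo-2H-pyran-4-yl]-1,2-dihydronaphthalene-2,3-dicarboxylate (racemic trans) | COC(=O)C1=Cc2cc(OC)c(OC)cc2[C@@H](c2cc(C(=O)OC)oc(=O)c2)[C@@H]1C(=O)OC.COC(=O)C1=Cc2cc(OC)c(OC)cc2[C@H](c2cc(C(=O)OC)oc(=O)c2)[C@H]1C(=O)OC | intermediate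
12 | dimethyl (1R,2S)-6,7-dimethoxy-1-[6-(methoxycarbonyl)-2-oxo-2H-pyran-4-yl]-1,2-dihydronaphthalene-2,3-dicarboxylate | COC(=O)C1=Cc2cc(OC)c(OC)cc2[C@@H](c2cc(C(=O)OC)oc(=O)c2)[C@@H]1C(=O)OC | intermediate
13 | (1R,2S)-1-(6-carboxy-2-oxo-2H-pyran-4-yl)-6,7-dihydroxy-1,2-dihydronaphthalene-2,3-dicarboxylic acid | O=C(O)C1=Cc2cc(O)c(O)cc2[C@@H](c2cc(C(=O)O)oc(=O)c2)[C@@H]1C(=O)O | target

**Step count and risks**

Total step count: 8. Longest linear sequence: 6 steps (steps 1, 2, 5, 6, 7, 8; the branch through steps 3 and 4 joins at step 5 and is equally long).

Steps most likely to fail: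

Step 6. The acid-induced closure may take a wrong course: attack at the ester-bearing alkene carbon with five-ring formation, degradation of the protonated pyranone, or oligomerisation. The delocalised phosphonate anion may also olefinate the electron-rich aldehyde only sluggishly. The fallback replaces the cationic closure by an aryl-radical closure; it sets out from 8 and comes back at 11. Compound 8 is olefinated (DBU, CH2Cl2) with commercial 2-bromo-4,5-dimethoxybenzaldehyde to give dimethyl (2E,3E)-2-[(2-bromo-4,5-dimethoxyphenyl)methylidene]-3-{[6-(methoxycarbonyl)-2-oxo-2H-pyran-4-yl]methylidene}butanedioate F1. Slow addition of Bu3SnH/AIBN in benzene at 80 °C generates the aryl radical, which should add 6-endo to the CH terminus of the pyranyl alkylidene ester, since the exo carbon is fully substituted. Hydrogen transfer to the resulting α-ester radical, followed if needed by equilibration of cis or double-bond isomers with catalytic DBU (harmless at the racemic stage), leads to 11.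

Step 5. Double olefination, base-induced migration of the new double bond out of conjugation, or attack of the carbanion on the pyranone may occur. The fallback builds the triene by a Wittig reaction and a stepwise Stobbe-type second condensation, and so also does without the bis-phosphonate 7 and its preparation in steps 3 and 4. It sets out from 4 and comes back at 10, which is then closed with triflic acid to 11 as in the second stage of step 6. Triphenylphosphine and dimethyl maleate give in the flask the ylide dimethyl 2-(triphenyl-λ5-phosphanylidene)butanedioate F2, which olefinates 4 to dimethyl (2E)-2-{[6-(methoxycarbonyl)-2-oxo-2H-pyran-4-yl]methylidene}butanedioate F3. LDA at −78 °C deprotonates the doubly activated CH2 group, the enolate adds to 9, and acetic anhydride traps the alkoxide as dimethyl 2-[(acetyloxy)(3,4-dimethoxyphenyl)methyl]-3-{[6-(methoxycarbonyl)-2-oxo-2H-pyran-4-yl]methylidene}butanedioate F4. DBU then eliminates acetic acid to give 10.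

Step 8. Cleavage of the conjugated and hindered methyl esters may be incomplete, and long exposure to the Lewis acid may damage the lactone or the styrenic double bond. The fallback separates ether and ester cleavage and uses a different ester cleavage mechanism; it sets out from 12 and comes back at 13. BBr3 at −78 to −20 °C removes only the two aryl methyl ethers and gives dimethyl (1R,2S)-6,7-dihydroxy-1-[6-(methoxycarbonyl)-2-oxo-2H-pyran-4-yl]-1,2-dihydronaphthalene-2,3-dicarboxylate F5. Its three methyl esters are then hydrolysed with trimethyltin hydroxide in 1,2-dichloroethane at 70 °C, followed by dilute acid, conditions known to spare α-stereocentres, to give 13.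

**Further compounds**

F1 | step 6 | dimethyl (2E,3E)-2-[(2-bromo-4,5-dimethoxyphenyl)methylidene]-3-{[6-(methoxycarbonyl)-2-oxo-2H-pyran-4-yl]methylidene}butanedioate | COC(=O)C(=C/c1cc(OC)c(OC)cc1Br)/C(C(=O)OC)=C\c1cc(C(=O)OC)oc(=O)c1
F2 | step 5 | dimethyl 2-(triphenyl-λ5-phosphanylidene)butanedioate | COC(=O)CC(=P(c1ccccc1)(c1ccccc1)c1ccccc1)C(=O)OC
F3 | step 5 | dimethyl (2E)-2-{[6-(methoxycarbonyl)-2-oxo-2H-pyran-4-yl]methylidene}butanedioate | COC(=O)C/C(C(=O)OC)=C\c1cc(C(=O)OC)oc(=O)c1
F4 | step 5 | dimethyl 2-[(acetyloxy)(3,4-dimethoxyphenyl)methyl]-3-{[6-(methoxycarbonyl)-2-oxo-2H-pyran-4-yl]methylidene}butanedioate (diastereomer mixture) | COC(=O)C(C(OC(C)=O)c1ccc(OC)c(OC)c1)/C(C(=O)OC)=C\c1cc(C(=O)OC)oc(=O)c1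
F5 | step 8 | dimethyl (1R,2S)-6,7-dihydroxy-1-[6-(methoxycarbonyl)-2-oxo-2H-pyran-4-yl]-1,2-dihydronaphthalene-2,3-dicarboxylate | COC(=O)C1=Cc2cc(O)c(O)cc2[C@@H](c2cc(C(=O)OC)oc(=O)c2)[C@@H]1C(=O)OC
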